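## Structural features

The target is a dimer of 7,8,4'-trihydroxyflavan-3,4-diol whose two halves are held together by a single ether oxygen between their C-4 atoms, with no carbon–carbon bond between them. Each half is a chroman: a 1,2,3-trioxygenated ring A (O-1, 8-OH, 7-OH) is fused to the dihydropyran ring C, which carries a 4-hydroxyphenyl ring B at C-2, a hydroxyl at C-3 and the bridging oxygen at C-4. C-2, C-3 and C-4 form a contiguous stereotriad in each half; half A is all-cis (2R,3R,4R) and half B is 2,3-trans-3,4-cis (2S,3R,4R), so the halves are C-2 epimers and need separate syntheses. The bridge is a doubly benzylic ether with a para 7-oxygen and an ortho O-1 on each side, so acid ionises it to flavan-4-yl cations; hydrogenolysis is excluded for the same reason, the catechol units are sensitive to air and base, and a free 4'-phenol lets base open O-1–C-2. The main difficulty is to join two hindered secondary benzylic carbons through oxygen with that oxygen cis to O-3 in both halves, although a flavan-4-yl cation takes up nucleophiles trans to O-3. The second difficulty is the all-cis triad of half A with its axial 3-oxygen. Of the six bonds of ring C in half A, O-1–C-8a alone ends at no stereogenic atom, and its carbon terminus is an arene position, lying between the oxygenated C-8 and C-4a, where a bromine atom can be placed. The key step exploits exactly this bond: the triad is assembled on an open chain and ring C is then closed by aryl–oxygen coupling.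

## Logic of the disconnections

**29 ⇒ 28 ⇒ 27.** The six aryl O–allyl bonds and the acetal on O-3 of half A are cut first. Allyl aryl ethers leave under zerovalent palladium without acid or hydrogen, and the silyloxymethyl acetal leaves with fluoride. All earlier intermediates are then neutral ethers with no free phenol. The demand is that fluoride is used before the phenols are free and that the last step runs without acid and without air.

**27 ⇒ 26 ⇒ 25 ⇒ 24.** The C-3–H bond of half B is cut (retron: 26). In 24 the 3-oxygen of half B is trans to the bridge, which is what cation chemistry delivers, and it is turned cis by oxidation and hydride return. This accepts the innate trans addition and repairs one centre afterwards. The demand is that hydride enters anti to the quasi-axial 4-alkoxy group, that 26 does not enolise at C-2 or C-4, and that O-3 of half B can be freed while O-3 of half A stays covered.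

**24 ⇒ 16 + 22.** The C-4–O bond on the half-B side is cut. 16 is the oxygen nucleophile, so its own C-4 is never ionised and the all-cis triad of half A survives. 22 is the C-4 electrophile of the 2,3-cis series, whose cation is attacked anti to O-3 and anti to the 2-aryl group. Only half B can be the cation, because its wrong relation to O-3 can be corrected at C-3 while that of half A could not. The gain is two monomers of the same constitution. The demand is that 22 is activated without ionising 16 or 24, which is met by passing through 23 with a catalytic silyl triflate at low temperature.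

**22 ⇒ 21 ⇒ 20.** The two acetates are cut back to the acetal and the free 4-hydroxyl. 20 is the mirror image of 16, so one sequence run with the two antipodes of one ligand serves both halves. The acetate on O-3 is the group that is later removed in the presence of the acetal of half A, and the acetate on O-4 is the leaving group.

**16 ⇒ 15 (and 20 ⇒ 19).** The bond O-1–C-8a is cut; this is the key disconnection. It removes the ring without removing a stereocentre and leaves an open-chain triol whose three centres can be set by acyclic stereocontrol. The demand is that only the ring-B carbinol can reach C-8a: the other benzylic hydroxyl would close a four-membered ring, and O-3 must carry a group that cannot migrate to a neighbouring alkoxide in hot carbonate base.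

**15 ⇒ 14 (and 19 ⇒ 18).** The C–H bond of the ring-B carbinol is cut (retron: β-hydroxy ketone). The existing hydroxyl delivers hydride internally and sets the 1,3-anti relation that becomes 2,3-cis in the ring.

**14 ⇒ 11 + 13 (and 18 ⇒ 17 + 13); 13 ⇒ 12 ⇒ 6.** The aryl–carbonyl bond is cut, with 11 (or 17) as the acyl partner and 13 as the aryl nucleophile. 13 goes back through 12 to 6 and is made once for both series. The coupling is neutral, so the β-hydroxy thioester neither reverts by retro-aldol nor epimerises. The demand is that palladium inserts into the C–S bond faster than into the hindered aryl bromide or the allyl ethers.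

**11 and 17 ⇒ 4 + 10.** The bond between the future C-3 and C-4 is cut by an anti glycolate aldol. The α-oxygen of 10 is an ether-type acetal oxygen for two reasons. A trialkylsilyloxy group on such a ketene acetal steers the tin-mediated aldol to the syn adduct, whereas an ether oxygen that can bind tin gives anti. The same acetal also cannot wander between oxygens in the ring closure, as a silyl ether flanked by two free hydroxyls could. The demand is anti selectivity and face selectivity from the chiral diamine, in both antipodal series.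

**10 ⇒ 9 ⇒ 8 ⇒ 7; 4 ⇒ 2 ⇒ 1 + 3; 6 ⇒ 5 + 3.** Enol silylation, ester-to-thioester exchange, O-alkylation, ether cleavage and two Williamson etherifications lead back to 1, 3, 5 and 7.

## Other disconnections considered

Alternative 1: The cut is at the C-3–O and C-4–O bonds of half B; no ring is opened. In the forward sense OsO4 with a cinchona alkaloid ligand would add across C-3=C-4 of the (2R)-2H-chromene A2 on the face away from the 2-aryl group and give the 2,3-trans-3,4-cis diol A1 (2S,3R,4R).
- In its favour: two C–O bonds and two stereocentres form in one concerted [3+2] step, substrate bias and ligand bias can be matched, and the triad of half B appears directly in its final configuration with no inversion at C-3.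
- Against it here: A1 is a monomer with a free 4-hydroxyl, and the bridge is still to be made. With A1 as nucleophile, half A must be the cation and would add trans to its O-3, which is wrong for an all-cis half. With A1 as electrophile, the C-4 centre just made is erased and re-formed trans to O-3, which is wrong again. OsO4 would also attack allyl ethers, so the phenols need silyl ethers that are labile to base and fluoride; A2 needs its own enantioselective synthesis; and O-3 and O-4 of A1 must be told apart.
- Comparison: on structure, Alternative 1 is the better way to the half-B triad taken alone (one step against etherification, oxidation and reduction), and its outcome is at least as predictable as the hydride addition of step 21. On mechanism it offers nothing for the C-4–O–C-4 bond, which the chosen plan solves by letting half B be the cation. On step economy it is equal or shorter for the monomer but leaves the union without a stereochemically sound step.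

Alternative 2: The cut is at O-1–C-2 of half B, broken and re-formed in one operation. In the forward sense aqueous base would deprotonate the free 4'-phenol of the bis-all-cis ether A4, the phenoxide would expel O-1 as a ring-A phenoxide (quinone-methide-type elimination), and conjugate re-addition would close ring C again (6-exo) under thermodynamic control to give A3 with the 2S, 2,3-trans arrangement.
- In its favour: it follows the probable biogenesis, needs no reagent beyond base, and needs only one enantiomeric series of monomer, since both halves start as (2R,3R,4R). On material economy this is better than the chosen plan, which runs its sequence in both mirror-image series.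
- Against it: the preference for an equatorial over an axial 3-hydroxyl is small, so the epimerisation is expected to stop at a mixture of A3 and A4. The two 4'-oxygens must be differentiated. Above all, A4 has the bridge oxygen cis to O-3 on both halves, which is the one arrangement that addition to a flavan-4-yl cation does not provide, so the hard problem is moved into the synthesis of A4.
- Comparison: structurally it inverts C-2 where the chosen plan inverts C-3 of half B. Mechanistically it is an equilibrium, whereas steps 20 and 21 are kinetically controlled. In step count one operation would replace three, which is better, but only if A4 were at hand.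

Alternative 3: The cut is at C-3–C-4 and O-1–C-2 of half A, with the bridge oxygen already on the future C-4. In the forward sense BF3·OEt2 would ionise the acetoxy acetal A6 (carried by O-4 of a 3-O-silylated half B) in an ortho-quinone-methide-forming step, and the (Z)-vinylsilane A7 would add across C-4 and O-1 in an inverse-demand hetero-Diels–Alder reaction to give A5. Tamao–Fleming oxidation of the C–Si bond with retention would then give the 3-hydroxyl.
- In its favour: it is the most convergent plan. One ring, two skeletal bonds and three stereocentres form in one step, against one ring, one bond and no stereocentre in the chosen key step. The bridge is made as an acetal from an aldehyde, which avoids the hindered cation etherification of step 18. On both points it is the better plan, and the 2,3-cis relation follows from the (Z) geometry.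
- Against it: the absolute configuration of three new centres would have to be induced by half B through the acetal oxygen, and the endo or exo orientation that fixes C-4 relative to C-2 and C-3 is not secured. BF3·OEt2 can also ionise the other C–O bond of the mixed acetal (C-4–O of half B), which would scramble that centre. The β-silyl cation may lose silicon instead of closing the ring. A6 itself needs a half-B diol of the type A1 with O-3 and O-4 differentiated.
- Comparison: the chosen plan sets every stereocentre by a reaction of established sense and closes ring C without touching any of them. Alternative 3 would be shorter in its longest linear sequence if its selectivities held, but it rests on three unproven selectivities in one step.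

Key step: step 11

Abbreviations: allyl = prop-2-en-1-yl; TOM = (triisopropylsilyloxy)methyl, CH2OSi(i-Pr)3; chroman = 3,4-dihydro-2H-chromene.

Remarks on the chemistry (assumptions):
- The L-proline-derived diamine (S)-1-ethyl-2-(piperidin-1-ylmethyl)pyrrolidine is taken to give the (2R,3R)-anti adduct with an α-alkoxy ketene silyl thioacetal and a benzaldehyde; if the sense were the opposite, the two diamine antipodes would change places between steps 7 and 12.
- The CIP label of C-3 changes with the groups on O-3 and O-4 (compounds 22 and 23); this is a change of priorities only.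
- Methyl glycolate is used as the commercial form of the glycolic acid unit.

## Route

Step 1
Reactants: 1 2-bromo-3-hydroxy-4-methoxybenzaldehyde
Product: 2 2-bromo-3,4-dihydroxybenzaldehyde
Conditions: BBr3, CH2Cl2, −78 °C to 0 °C; then H2O
Reagents that add atoms: none
Why: Lewis-acid ether cleavage: boron binds the methoxy oxygen and bromide attacks the methyl group; the aldehyde and the aryl bromide are inert at low temperature.

Step 2
Reactants: 2 2-bromo-3,4-dihydroxybenzaldehyde; 3 allyl bromide
Product: 4 3,4-bis(allyloxy)-2-bromobenzaldehyde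
Conditions: 3 (2.5 equiv), K2CO3, DMF, 50 °C
Reagents that add atoms: allyl bromide C=CCBr
Why: Williamson ether synthesis; each of the two phenoxides is alkylated by SN2 on one molecule of 3, so two equivalents of 3 are consumed, and no stereocentre is involved.

Step 3
Reactants: 5 4-bromophenol; 3 allyl bromide
Product: 6 1-(allyloxy)-4-bromobenzene
Conditions: K2CO3, acetone, reflux
Reagents that add atoms: none
Why: Williamson ether synthesis on a simple phenol.

Step 4
Reactants: 7 methyl glycolate
Product: 8 methyl 2-[(triisopropylsilyloxy)methoxy]acetate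
Conditions: i-Pr2NEt, CH2Cl2, 0 °C to rt
Reagents that add atoms: (triisopropylsilyloxy)methyl chloride ClCO[Si](C(C)C)(C(C)C)C(C)C
Why: O-alkylation of the primary hydroxyl by the chloromethyl ether (acetal formation of the alkoxymethyl type); the result is an ether-type α-oxygen that is cleaved later by fluoride and cannot migrate.

Step 5
Reactants: 8 methyl 2-[(triisopropylsilyloxy)methoxy]acetate
Product: 9 S-ethyl 2-[(triisopropylsilyloxy)methoxy]ethanethioate
Conditions: AlMe3, EtSH, CH2Cl2, 0 °C to rt
Reagents that add atoms: ethanethiol CCS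
Why: Aluminium thiolate transesterification: Me2AlSEt formed in the flask converts the methyl ester into the thioester, which is needed both for the aldol and for the later ketone synthesis.

Step 6
Reactants: 9 S-ethyl 2-[(triisopropylsilyloxy)methoxy]ethanethioate
Product: 10 (Z)-1-(ethylsulfanyl)-1-(trimethylsilyloxy)-2-[(triisopropylsilyloxy)methoxy]ethene
Conditions: LiN(i-Pr)2, Me3SiCl, THF, −78 °C
Reagents that add atoms: chlorotrimethylsilane C[Si](C)(C)Cl
Why: Kinetic enolisation of the thioester with the silyl chloride present traps the enolate on oxygen as the ketene silyl thioacetal; the (Z) isomer (alkoxy and ethylthio cis) is the one expected for α-alkoxy thioacetates.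

Step 7
Reactants: 4 3,4-bis(allyloxy)-2-bromobenzaldehyde; 10 (Z)-1-(ethylsulfanyl)-1-(trimethylsilyloxy)-2-[(triisopropylsilyloxy)methoxy]ethene
Product: 11 S-ethyl (2R,3R)-3-[3,4-bis(allyloxy)-2-bromophenyl]-3-hydroxy-2-[(triisopropylsilyloxy)methoxy]propanethioate
Conditions: Sn(OTf)2, (S)-1-ethyl-2-(piperidin-1-ylmethyl)pyrrolidine, Bu2Sn(OAc)2, CH2Cl2, −78 °C; then aq. NaHCO3
Reagents that add atoms: none
Why: Asymmetric Mukaiyama aldol under a chiral divalent tin Lewis acid; an ether-type α-oxygen that can bind tin leads to the anti adduct (a trialkylsilyloxy group would give syn), and the diamine on tin selects the aldehyde face. This sets the future C-3 (2R) and C-4 (3R) of half A.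

Step 8
Reactants: 6 1-(allyloxy)-4-bromobenzene
Product: 13 4-(allyloxy)phenylzinc chloride, via 4-(allyloxy)phenylmagnesium bromide 12 (not isolated)
Conditions: Mg, LiCl, THF, rt; then ZnCl2, THF, 0 °C; kept as a titrated THF solution under Ar
Reagents that add atoms: zinc dichloride Cl[Zn]Cl
Why: Grignard formation by magnesium insertion into the aryl bromide (assisted by LiCl) followed by transmetalation to zinc gives the arylzinc halide; the aryl allyl ether is inert to both metals at these temperatures. One batch of this solution serves steps 9 and 13.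

Step 9
Reactants: 11 S-ethyl (2R,3R)-3-[3,4-bis(allyloxy)-2-bromophenyl]-3-hydroxy-2-[(triisopropylsilyloxy)methoxy]propanethioate; 13 4-(allyloxy)phenylzinc chloride
Product: 14 (2R,3R)-3-[3,4-bis(allyloxy)-2-bromophenyl]-3-hydroxy-1-[4-(allyloxy)phenyl]-2-[(triisopropylsilyloxy)methoxy]propan-1-one
Conditions: 13 (2.5 equiv), PdCl2(PPh3)2 (5 mol %), THF–toluene, rt; then aq. NH4Cl
Reagents that add atoms: none
Why: Fukuyama coupling: zerovalent palladium inserts into the C–S bond, the arylzinc transmetalates and reductive elimination gives the aryl ketone under neutral conditions, so neither retro-aldol nor epimerisation at the α-carbon is expected. The C–S bond should react faster than the doubly ortho-substituted aryl bromide and the allyl ethers.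

Step 10
Reactants: 14 (2R,3R)-3-[3,4-bis(allyloxy)-2-bromophenyl]-3-hydroxy-1-[4-(allyloxy)phenyl]-2-[(triisopropylsilyloxy)methoxy]propan-1-one
Product: 15 (1R,2S,3R)-1-[3,4-bis(allyloxy)-2-bromophenyl]-3-[4-(allyloxy)phenyl]-2-[(triisopropylsilyloxy)methoxy]propane-1,3-diol
Conditions: Me4NBH(OAc)3, MeCN–AcOH, −30 °C
Reagents that add atoms: none
Why: Evans–Saksena reduction: the free hydroxyl exchanges an acetate on boron and delivers hydride internally through a chair-like six-membered transition state, giving the 1,3-anti diol. This sets the future C-2 (3R here), syn to the central oxygen.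

Step 11
Reactants: 15 (1R,2S,3R)-1-[3,4-bis(allyloxy)-2-bromophenyl]-3-[4-(allyloxy)phenyl]-2-[(triisopropylsilyloxy)methoxy]propane-1,3-diol
Product: 16 (2R,3R,4R)-7,8-bis(allyloxy)-2-[4-(allyloxy)phenyl]-3-[(triisopropylsilyloxy)methoxy]chroman-4-ol
Conditions: CuI (10 mol %), 3,4,7,8-tetramethyl-1,10-phenanthroline (20 mol %), Cs2CO3, toluene, 110 °C, Ar
Reagents that add atoms: none
Why: Ullmann-type intramolecular C–O coupling: Cs2CO3 and ligated CuI convert the ring-B carbinol into a monovalent copper alkoxide, the neighbouring aryl bromide adds oxidatively to give a trivalent aryl copper alkoxide, and reductive elimination forms O-1–C-8a. The closest known reaction type is the copper-catalysed intramolecular O-arylation of 3-(2-halophenyl)propan-1-ols to chromans. Ring C closes in a 6-exo mode at the aromatic carbon, through a seven-membered aryl–copper–alkoxide metallacycle. The step creates no stereocentre and touches no bond at C-2, C-3 or C-4, so the anti,syn triad of 15 appears as the all-cis triad of 16. The selectivity required is chemoselectivity alone: the hydroxyl beside ring A could reach C-8a only through a four-membered ring, and O-3 is blocked as an acetal ether that has no way of shifting to a neighbouring alkoxide, which rules out a five-membered closure. Copper is preferred to palladium because the benzylic alkoxides then do not suffer β-hydride elimination and the three allyl ethers are not ionised. Working under argon limits oxidation of the free benzylic alcohol to the ketone, and the electron-rich phenanthroline ligand speeds up oxidative addition so that ring closure outruns loss of bromine by reduction.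

Step 12
Reactants: 4 3,4-bis(allyloxy)-2-bromobenzaldehyde; 10 (Z)-1-(ethylsulfanyl)-1-(trimethylsilyloxy)-2-[(triisopropylsilyloxy)methoxy]ethene
Product: 17 S-ethyl (2S,3S)-3-[3,4-bis(allyloxy)-2-bromophenyl]-3-hydroxy-2-[(triisopropylsilyloxy)methoxy]propanethioate
Conditions: Sn(OTf)2, (R)-1-ethyl-2-(piperidin-1-ylmethyl)pyrrolidine, Bu2Sn(OAc)2, CH2Cl2, −78 °C; then aq. NaHCO3
Reagents that add atoms: none
Why: The same anti-selective Mukaiyama aldol as step 7 with the antipodal diamine, which should give the mirror-image adduct for half B.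

Step 13
Reactants: 17 S-ethyl (2S,3S)-3-[3,4-bis(allyloxy)-2-bromophenyl]-3-hydroxy-2-[(triisopropylsilyloxy)methoxy]propanethioate; 13 4-(allyloxy)phenylzinc chloride
Product: 18 (2S,3S)-3-[3,4-bis(allyloxy)-2-bromophenyl]-3-hydroxy-1-[4-(allyloxy)phenyl]-2-[(triisopropylsilyloxy)methoxy]propan-1-one
Conditions: 13 (2.5 equiv), PdCl2(PPh3)2 (5 mol %), THF–toluene, rt; then aq. NH4Cl
Reagents that add atoms: none
Why: Fukuyama coupling as in step 9, in the mirror-image series and with a second portion of the same arylzinc solution.

Step 14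
Reactants: 18 (2S,3S)-3-[3,4-bis(allyloxy)-2-bromophenyl]-3-hydroxy-1-[4-(allyloxy)phenyl]-2-[(triisopropylsilyloxy)methoxy]propan-1-one
Product: 19 (1S,2R,3S)-1-[3,4-bis(allyloxy)-2-bromophenyl]-3-[4-(allyloxy)phenyl]-2-[(triisopropylsilyloxy)methoxy]propane-1,3-diol
Conditions: Me4NBH(OAc)3, MeCN–AcOH, −30 °C
Reagents that add atoms: none
Why: Evans–Saksena 1,3-anti reduction as in step 10; it sets the future C-2 of half B as S and cis to O-3, which the later etherification requires.

Step 15
Reactants: 19 (1S,2R,3S)-1-[3,4-bis(allyloxy)-2-bromophenyl]-3-[4-(allyloxy)phenyl]-2-[(triisopropylsilyloxy)methoxy]propane-1,3-diol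
Product: 20 (2S,3S,4S)-7,8-bis(allyloxy)-2-[4-(allyloxy)phenyl]-3-[(triisopropylsilyloxy)methoxy]chroman-4-ol
Conditions: CuI (10 mol %), 3,4,7,8-tetramethyl-1,10-phenanthroline (20 mol %), Cs2CO3, toluene, 110 °C, Ar
Reagents that add atoms: none
Why: The same copper-catalysed Ullmann-type aryl–oxygen closure as step 11 on the enantiomer; ring C of half B closes at O-1–C-8a with all three centres untouched.

Step 16
Reactants: 20 (2S,3S,4S)-7,8-bis(allyloxy)-2-[4-(allyloxy)phenyl]-3-[(triisopropylsilyloxy)methoxy]chroman-4-ol
Product: 21 (2S,3S,4S)-7,8-bis(allyloxy)-2-[4-(allyloxy)phenyl]chroman-3,4-diol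
Conditions: Bu4NF, THF, rt
Reagents that add atoms: none
Why: Fluoride attacks silicon and the resulting hemiacetal loses formaldehyde, freeing O-3; aryl allyl ethers and the benzylic alcohol are stable to fluoride.

Step 17
Reactants: 21 (2S,3S,4S)-7,8-bis(allyloxy)-2-[4-(allyloxy)phenyl]chroman-3,4-diol
Product: 22 (2S,3R,4S)-7,8-bis(allyloxy)-2-[4-(allyloxy)phenyl]chroman-3,4-diyl diacetate (all-cis)
Conditions: Ac2O, pyridine, DMAP (cat.), CH2Cl2, 0 °C to rt
Reagents that add atoms: acetic anhydride CC(=O)OC(C)=O
Why: Acylation of both secondary hydroxyls; the 4-acetate becomes the leaving group and the 3-acetate the participating group, which is removable later in the presence of the acetal on half A.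

Step 18
Reactants: 16 (2R,3R,4R)-7,8-bis(allyloxy)-2-[4-(allyloxy)phenyl]-3-[(triisopropylsilyloxy)methoxy]chroman-4-ol; 22 (2S,3R,4S)-7,8-bis(allyloxy)-2-[4-(allyloxy)phenyl]chroman-3,4-diyl diacetate
Product: 24 (2R,3R,4R)-7,8-bis(allyloxy)-2-[4-(allyloxy)phenyl]-3-[(triisopropylsilyloxy)methoxy]chroman-4-yl (2S,3S,4R)-3-acetoxy-7,8-bis(allyloxy)-2-[4-(allyloxy)phenyl]chroman-4-yl ether, via 4-O-trimethylsilyl ether 23 (not isolated)
Conditions: 16, (Me3Si)2NH, Me3SiOTf (cat.), CH2Cl2, rt, volatiles removed; then 22, Me3SiOTf (0.1 equiv), 4 Å sieves, CH2Cl2, −78 to −50 °C; Et3N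
Reagents that add atoms: none
Why: Lewis-acid-promoted SN1 etherification of a flavan-4-yl acetate: the silyl triflate ionises the 4-acetate, the axial 3-acetoxy group bridges the cation as an acetoxonium ion, and the silyl ether oxygen of 23 attacks C-4 anti to O-3 and to the 2-aryl group, setting C-4 of half B as R. The silyl group passes to acetate and the catalyst is regenerated, so no Brønsted acid is formed. C-4 of half A is not ionised, because that half reacts only through oxygen.

Step 19
Reactants: 24 (2R,3R,4R)-7,8-bis(allyloxy)-2-[4-(allyloxy)phenyl]-3-[(triisopropylsilyloxy)methoxy]chroman-4-yl (2S,3S,4R)-3-acetoxy-7,8-bis(allyloxy)-2-[4-(allyloxy)phenyl]chroman-4-yl ether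
Product: 25 (2R,3R,4R)-7,8-bis(allyloxy)-2-[4-(allyloxy)phenyl]-3-[(triisopropylsilyloxy)methoxy]chroman-4-yl (2S,3S,4R)-7,8-bis(allyloxy)-2-[4-(allyloxy)phenyl]-3-hydroxychroman-4-yl ether
Conditions: K2CO3, MeOH–THF, 0 °C to rt
Reagents that add atoms: none
Why: Base-catalysed transesterification removes the acetate; the bis-benzylic ether, the acetal and the allyl ethers are stable to carbonate in methanol while no phenol is free.

Step 20
Reactants: 25 (2R,3R,4R)-7,8-bis(allyloxy)-2-[4-(allyloxy)phenyl]-3-[(triisopropylsilyloxy)methoxy]chroman-4-yl (2S,3S,4R)-7,8-bis(allyloxy)-2-[4-(allyloxy)phenyl]-3-hydroxychroman-4-yl ether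
Product: 26 (2R,3R,4R)-7,8-bis(allyloxy)-2-[4-(allyloxy)phenyl]-3-[(triisopropylsilyloxy)methoxy]chroman-4-yl (2S,4R)-7,8-bis(allyloxy)-2-[4-(allyloxy)phenyl]-3-oxochroman-4-yl ether
Conditions: Dess–Martin periodinane, NaHCO3, CH2Cl2, 0 °C to rt
Reagents that add atoms: none
Why: Dess–Martin oxidation of the secondary alcohol under buffered, non-enolising conditions; the ketone is carried on without chromatography so that C-2 and C-4 of half B are not exposed to enolisation.

Step 21
Reactants: 26 (2R,3R,4R)-7,8-bis(allyloxy)-2-[4-(allyloxy)phenyl]-3-[(triisopropylsilyloxy)methoxy]chroman-4-yl (2S,4R)-7,8-bis(allyloxy)-2-[4-(allyloxy)phenyl]-3-oxochroman-4-yl ether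
Product: 27 (2R,3R,4R)-7,8-bis(allyloxy)-2-[4-(allyloxy)phenyl]-3-[(triisopropylsilyloxy)methoxy]chroman-4-yl (2S,3R,4R)-7,8-bis(allyloxy)-2-[4-(allyloxy)phenyl]-3-hydroxychroman-4-yl ether
Conditions: NaBH4, THF–MeOH, −40 °C
Reagents that add atoms: none
Why: Hydride reduction of a cyclic α-alkoxy ketone: with the 2-aryl group equatorial the 4-alkoxy group is quasi-axial, and a small hydride should enter anti to that C–O bond (Felkin–Anh polar and torsional control, axial attack), giving the equatorial 3-hydroxyl cis to O-4 and trans to the aryl group (3R). NaBH4 is chosen over LiBH(sec-Bu)3 because a hindered hydride tends to attack flavan-3-ones anti to the 2-aryl group, which would here return the 2,3-cis alcohol.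

Step 22
Reactants: 27 (2R,3R,4R)-7,8-bis(allyloxy)-2-[4-(allyloxy)phenyl]-3-[(triisopropylsilyloxy)methoxy]chroman-4-yl (2S,3R,4R)-7,8-bis(allyloxy)-2-[4-(allyloxy)phenyl]-3-hydroxychroman-4-yl ether
Product: 28 (2R,3R,4R)-7,8-bis(allyloxy)-2-[4-(allyloxy)phenyl]-3-hydroxychroman-4-yl (2S,3R,4R)-7,8-bis(allyloxy)-2-[4-(allyloxy)phenyl]-3-hydroxychroman-4-yl ether
Conditions: Bu4NF, THF, rt
Reagents that add atoms: none
Why: Fluoride cleavage of the silyloxymethyl acetal (attack at silicon, loss of formaldehyde) frees O-3 of half A while all phenols are still allylated, so no phenoxide is exposed to the basic fluoride.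

Step 23
Reactants: 28 (2R,3R,4R)-7,8-bis(allyloxy)-2-[4-(allyloxy)phenyl]-3-hydroxychroman-4-yl (2S,3R,4R)-7,8-bis(allyloxy)-2-[4-(allyloxy)phenyl]-3-hydroxychroman-4-yl ether
Product: 29 (2R,3R,4R)-3,7,8-trihydroxy-2-(4-hydroxyphenyl)chroman-4-yl (2S,3R,4R)-3,7,8-trihydroxy-2-(4-hydroxyphenyl)chroman-4-yl ether (CNP0241481.1)
Conditions: Pd(PPh3)4 (cat.), morpholine, degassed THF, rt, Ar
Reagents that add atoms: none
Why: Tsuji–Trost deallylation: zerovalent palladium ionises each aryl allyl ether to a π-allyl complex and a phenoxide, and morpholine takes the allyl group. The medium is free of acid and hydrogen, so the bis-benzylic ether and the C-2–O-1 bonds should survive.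

## Compound list

1 | 2-bromo-3-hydroxy-4-methoxybenzaldehyde | COc1ccc(C=O)c(Br)c1O | starting material
2 | 2-bromo-3,4-dihydroxybenzaldehyde | O=Cc1ccc(O)c(O)c1Br | intermediate
3 | allyl bromide | C=CCBr | starting material
4 | 3,4-bis(allyloxy)-2-bromobenzaldehyde | O=Cc1ccc(OCC=C)c(OCC=C)c1Br | intermediate
5 | 4-bromophenol | Oc1ccc(Br)cc1 | starting material
6 | 1-(allyloxy)-4-bromobenzene | C=CCOc1ccc(Br)cc1 | intermediate
7 | methyl glycolate | COC(=O)CO | starting material
8 | methyl 2-[(triisopropylsilyloxy)methoxy]acetate | COC(=O)COCO[Si](C(C)C)(C(C)C)C(C)C | intermediate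
9 | S-ethyl 2-[(triisopropylsilyloxy)methoxy]ethanethioate | CCSC(=O)COCO[Si](C(C)C)(C(C)C)C(C)C | intermediate
10 | (Z)-1-(ethylsulfanyl)-1-(trimethylsilyloxy)-2-[(triisopropylsilyloxy)methoxy]ethene | CCS/C(O[Si](C)(C)C)=C\OCO[Si](C(C)C)(C(C)C)C(C)C | intermediate
11 | S-ethyl (2R,3R)-3-[3,4-bis(allyloxy)-2-bromophenyl]-3-hydroxy-2-[(triisopropylsilyloxy)methoxy]propanethioate | CCSC(=O)[C@H](OCO[Si](C(C)C)(C(C)C)C(C)C)[C@H](O)c1ccc(OCC=C)c(OCC=C)c1Br | intermediate
12 | 4-(allyloxy)phenylmagnesium bromide | C=CCOc1ccc([Mg]Br)cc1 | intermediate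
13 | 4-(allyloxy)phenylzinc chloride | C=CCOc1ccc([Zn]Cl)cc1 | intermediate
14 | (2R,3R)-3-[3,4-bis(allyloxy)-2-bromophenyl]-3-hydroxy-1-[4-(allyloxy)phenyl]-2-[(triisopropylsilyloxy)methoxy]propan-1-one | C=CCOc1ccc(cc1)C(=O)[C@H](OCO[Si](C(C)C)(C(C)C)C(C)C)[C@H](O)c1ccc(OCC=C)c(OCC=C)c1Br | intermediate
15 | (1R,2S,3R)-1-[3,4-bis(allyloxy)-2-bromophenyl]-3-[4-(allyloxy)phenyl]-2-[(triisopropylsilyloxy)methoxy]propane-1,3-diol | C=CCOc1ccc(cc1)[C@@H](O)[C@H](OCO[Si](C(C)C)(C(C)C)C(C)C)[C@H](O)c1ccc(OCC=C)c(OCC=C)c1Br | intermediate
16 | (2R,3R,4R)-7,8-bis(allyloxy)-2-[4-(allyloxy)phenyl]-3-[(triisopropylsilyloxy)methoxy]chroman-4-ol | C=CCOc1ccc(cc1)[C@H]1Oc2c(ccc(OCC=C)c2OCC=C)[C@@H](O)[C@H]1OCO[Si](C(C)C)(C(C)C)C(C)C | intermediate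
17 | S-ethyl (2S,3S)-3-[3,4-bis(allyloxy)-2-bromophenyl]-3-hydroxy-2-[(triisopropylsilyloxy)methoxy]propanethioate | CCSC(=O)[C@@H](OCO[Si](C(C)C)(C(C)C)C(C)C)[C@@H](O)c1ccc(OCC=C)c(OCC=C)c1Br | intermediate
18 | (2S,3S)-3-[3,4-bis(allyloxy)-2-bromophenyl]-3-hydroxy-1-[4-(allyloxy)phenyl]-2-[(triisopropylsilyloxy)methoxy]propan-1-one | C=CCOc1ccc(cc1)C(=O)[C@@H](OCO[Si](C(C)C)(C(C)C)C(C)C)[C@@H](O)c1ccc(OCC=C)c(OCC=C)c1Br | intermediate
19 | (1S,2R,3S)-1-[3,4-bis(allyloxy)-2-bromophenyl]-3-[4-(allyloxy)phenyl]-2-[(triisopropylsilyloxy)methoxy]propane-1,3-diol | C=CCOc1ccc(cc1)[C@H](O)[C@@H](OCO[Si](C(C)C)(C(C)C)C(C)C)[C@@H](O)c1ccc(OCC=C)c(OCC=C)c1Br | intermediate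
20 | (2S,3S,4S)-7,8-bis(allyloxy)-2-[4-(allyloxy)phenyl]-3-[(triisopropylsilyloxy)methoxy]chroman-4-ol | C=CCOc1ccc(cc1)[C@@H]1Oc2c(ccc(OCC=C)c2OCC=C)[C@H](O)[C@@H]1OCO[Si](C(C)C)(C(C)C)C(C)C | intermediate
21 | (2S,3S,4S)-7,8-bis(allyloxy)-2-[4-(allyloxy)phenyl]chroman-3,4-diol | C=CCOc1ccc(cc1)[C@@H]1Oc2c(ccc(OCC=C)c2OCC=C)[C@H](O)[C@@H]1O | intermediate
22 | (2S,3R,4S)-7,8-bis(allyloxy)-2-[4-(allyloxy)phenyl]chroman-3,4-diyl diacetate (all-cis) | C=CCOc1ccc(cc1)[C@@H]1Oc2c(ccc(OCC=C)c2OCC=C)[C@H](OC(C)=O)[C@@H]1OC(C)=O | intermediate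
23 | (2R,3S,4R)-7,8-bis(allyloxy)-2-[4-(allyloxy)phenyl]-3-[(triisopropylsilyloxy)methoxy]-4-(trimethylsilyloxy)chroman (all-cis) | C=CCOc1ccc(cc1)[C@H]1Oc2c(ccc(OCC=C)c2OCC=C)[C@@H](O[Si](C)(C)C)[C@H]1OCO[Si](C(C)C)(C(C)C)C(C)C | intermediate
24 | (2R,3R,4R)-7,8-bis(allyloxy)-2-[4-(allyloxy)phenyl]-3-[(triisopropylsilyloxy)methoxy]chroman-4-yl (2S,3S,4R)-3-acetoxy-7,8-bis(allyloxy)-2-[4-(allyloxy)phenyl]chroman-4-yl ether | C=CCOc1ccc([C@H]2Oc3c(ccc(OCC=C)c3OCC=C)[C@@H](O[C@@H]3c4ccc(OCC=C)c(OCC=C)c4O[C@@H](c4ccc(OCC=C)cc4)[C@H]3OC(C)=O)[C@H]2OCO[Si](C(C)C)(C(C)C)C(C)C)cc1 | intermediate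
25 | (2R,3R,4R)-7,8-bis(allyloxy)-2-[4-(allyloxy)phenyl]-3-[(triisopropylsilyloxy)methoxy]chroman-4-yl (2S,3S,4R)-7,8-bis(allyloxy)-2-[4-(allyloxy)phenyl]-3-hydroxychroman-4-yl ether | C=CCOc1ccc([C@H]2Oc3c(ccc(OCC=C)c3OCC=C)[C@@H](O[C@@H]3c4ccc(OCC=C)c(OCC=C)c4O[C@@H](c4ccc(OCC=C)cc4)[C@H]3O)[C@H]2OCO[Si](C(C)C)(C(C)C)C(C)C)cc1 | intermediate
26 | (2R,3R,4R)-7,8-bis(allyloxy)-2-[4-(allyloxy)phenyl]-3-[(triisopropylsilyloxy)methoxy]chroman-4-yl (2S,4R)-7,8-bis(allyloxy)-2-[4-(allyloxy)phenyl]-3-oxochroman-4-yl ether | C=CCOc1ccc([C@H]2Oc3c(ccc(OCC=C)c3OCC=C)[C@@H](O[C@@H]3c4ccc(OCC=C)c(OCC=C)c4O[C@@H](c4ccc(OCC=C)cc4)C3=O)[C@H]2OCO[Si](C(C)C)(C(C)C)C(C)C)cc1 | intermediate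
27 | (2R,3R,4R)-7,8-bis(allyloxy)-2-[4-(allyloxy)phenyl]-3-[(triisopropylsilyloxy)methoxy]chroman-4-yl (2S,3R,4R)-7,8-bis(allyloxy)-2-[4-(allyloxy)phenyl]-3-hydroxychroman-4-yl ether | C=CCOc1ccc([C@H]2Oc3c(ccc(OCC=C)c3OCC=C)[C@@H](O[C@@H]3c4ccc(OCC=C)c(OCC=C)c4O[C@@H](c4ccc(OCC=C)cc4)[C@@H]3O)[C@H]2OCO[Si](C(C)C)(C(C)C)C(C)C)cc1 | intermediate
28 | (2R,3R,4R)-7,8-bis(allyloxy)-2-[4-(allyloxy)phenyl]-3-hydroxychroman-4-yl (2S,3R,4R)-7,8-bis(allyloxy)-2-[4-(allyloxy)phenyl]-3-hydroxychroman-4-yl ether | C=CCOc1ccc([C@H]2Oc3c(ccc(OCC=C)c3OCC=C)[C@@H](O[C@@H]3c4ccc(OCC=C)c(OCC=C)c4O[C@@H](c4ccc(OCC=C)cc4)[C@@H]3O)[C@H]2O)cc1 | intermediate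
29 | (2R,3R,4R)-3,7,8-trihydroxy-2-(4-hydroxyphenyl)chroman-4-yl (2S,3R,4R)-3,7,8-trihydroxy-2-(4-hydroxyphenyl)chroman-4-yl ether (CNP0241481.1) | Oc1ccc([C@H]2Oc3c(ccc(O)c3O)[C@@H](O[C@@H]3c4ccc(O)c(O)c4O[C@@H](c4ccc(O)cc4)[C@@H]3O)[C@H]2O)cc1 | target

## Step count and least certain steps

Total step count: 23 steps. Longest linear sequence: 15 steps (steps 4–6, 12–17 and 18–23).

**Step 11 (key step; the same holds for step 15).** The bromide is flanked by an alkoxy group and a branched chain, so oxidative addition to copper may be slow. In that case loss of bromine by reduction and oxidation of the free benzylic alkoxide next to ring A (β-hydride transfer to copper) can overtake ring closure; binding of copper by the 1,3-diol may slow the catalyst further. Fallback: the leaving group is changed before ring closure. Setting out from 15, an aromatic Finkelstein reaction (CuI, trans-N,N'-dimethylcyclohexane-1,2-diamine, NaI, 1,4-dioxane, 110 °C, no base, so no alkoxide is present) should give the aryl iodide (1R,2S,3R)-1-[3,4-bis(allyloxy)-2-iodophenyl]-3-[4-(allyloxy)phenyl]-2-[(triisopropylsilyloxy)methoxy]propane-1,3-diol F1. The iodide should close under the same CuI–phenanthroline–Cs2CO3 system at about 80 °C and returns to the route at 16.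

**Step 18.** The flavan-4-yl cation may alkylate carbon instead of oxygen (Friedel–Crafts attack on C-6 of an electron-rich ring A). The silyl triflate may also re-ionise the product ether, which would put C-4 of half A at risk. Both partners are hindered secondary centres, so the oxygen attack is slow. Fallback: thiophilic instead of oxophilic activation, under buffered conditions. Setting out from 22, thiolysis with 2-mercaptobenzothiazole and BF3·OEt2 should give (2S,3R,4R)-3-acetoxy-4-(1,3-benzothiazol-2-ylsulfanyl)-7,8-bis(allyloxy)-2-[4-(allyloxy)phenyl]chroman F2. F2 would be activated with AgBF4 in the presence of 2,6-di-tert-butyl-4-methylpyridine, 4 Å sieves and the free alcohol 16 at low temperature; the route is rejoined at 24.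

**Step 7 (and step 12).** The acetal oxygen may bind tin less well than a simple ether oxygen, which would erode the anti selectivity, and the ortho-bromo substituent of 4 may lower the face selectivity. Fallback: resolution in place of asymmetric induction. Setting out from 4 and 10, the aldol is run with the racemic diamine, the anti diastereomer is purified, and the racemic anti thioester (a 1:1 mixture of 11 and 17) is separated into its antipodes by preparative chromatography on a chiral stationary phase. Both antipodes are needed, so the material returns to the route at 11 and at 17.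

**Step 21.** Hydride may enter from the face of the 4-alkoxy group, steered by the 2-aryl group, which regenerates the 2,3-cis alcohol. Enolisation of 26 during oxidation or reduction may epimerise C-2 or C-4 of half B. Fallback: inversion by displacement instead of by redox. Setting out from 25, (CF3SO2)2O and pyridine should give the triflate (2R,3R,4R)-7,8-bis(allyloxy)-2-[4-(allyloxy)phenyl]-3-[(triisopropylsilyloxy)methoxy]chroman-4-yl (2S,3S,4R)-7,8-bis(allyloxy)-2-[4-(allyloxy)phenyl]-3-(trifluoromethanesulfonyloxy)chroman-4-yl ether F3. Treatment with Bu4NNO2 (Lattrell–Dax inversion, SN2 at C-3) would give the inverted nitrite ester (2R,3R,4R)-7,8-bis(allyloxy)-2-[4-(allyloxy)phenyl]-3-[(triisopropylsilyloxy)methoxy]chroman-4-yl (2S,3R,4R)-7,8-bis(allyloxy)-2-[4-(allyloxy)phenyl]-3-(nitrosooxy)chroman-4-yl ether F4, which hydrolyses on aqueous work-up to the alcohol and rejoins the route at 27.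

**Step 9 (and step 13).** Zerovalent palladium may ionise an aryl allyl ether and pass the allyl group to the arylzinc, which removes protecting groups. The free hydroxyl also consumes part of the zinc reagent. Fallback: a palladium-free ketone synthesis. Setting out from 11, MeNHOMe·HCl and i-PrMgCl should give the Weinreb amide (2R,3R)-3-[3,4-bis(allyloxy)-2-bromophenyl]-3-hydroxy-N-methoxy-N-methyl-2-[(triisopropylsilyloxy)methoxy]propanamide F5. Addition of an excess of the Grignard reagent 12 (made from 6 as in step 8, without ZnCl2) would give the ketone and rejoin the route at 14; the same applies to 17 and 18.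

## Further compounds

F1 | step 11 | (1R,2S,3R)-1-[3,4-bis(allyloxy)-2-iodophenyl]-3-[4-(allyloxy)phenyl]-2-[(triisopropylsilyloxy)methoxy]propane-1,3-diol | C=CCOc1ccc(cc1)[C@@H](O)[C@H](OCO[Si](C(C)C)(C(C)C)C(C)C)[C@H](O)c1ccc(OCC=C)c(OCC=C)c1I
F2 | step 18 | (2S,3R,4R)-3-acetoxy-4-(1,3-benzothiazol-2-ylsulfanyl)-7,8-bis(allyloxy)-2-[4-(allyloxy)phenyl]chroman | c1ccc2sc(S[C@@H]3c4ccc(OCC=C)c(OCC=C)c4O[C@@H](c4ccc(OCC=C)cc4)[C@H]3OC(C)=O)nc2c1
F0 | step 7 | none | none
F3 | step 21 | (2R,3R,4R)-7,8-bis(allyloxy)-2-[4-(allyloxy)phenyl]-3-[(triisopropylsilyloxy)methoxy]chroman-4-yl (2S,3S,4R)-7,8-bis(allyloxy)-2-[4-(allyloxy)phenyl]-3-(trifluoromethanesulfonyloxy)chroman-4-yl ether | C=CCOc1ccc([C@H]2Oc3c(ccc(OCC=C)c3OCC=C)[C@@H](O[C@@H]3c4ccc(OCC=C)c(OCC=C)c4O[C@@H](c4ccc(OCC=C)cc4)[C@H]3OS(=O)(=O)C(F)(F)F)[C@H]2OCO[Si](C(C)C)(C(C)C)C(C)C)cc1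
F4 | step 21 | (2R,3R,4R)-7,8-bis(allyloxy)-2-[4-(allyloxy)phenyl]-3-[(triisopropylsilyloxy)methoxy]chroman-4-yl (2S,3R,4R)-7,8-bis(allyloxy)-2-[4-(allyloxy)phenyl]-3-(nitrosooxy)chroman-4-yl ether | C=CCOc1ccc([C@H]2Oc3c(ccc(OCC=C)c3OCC=C)[C@@H](O[C@@H]3c4ccc(OCC=C)c(OCC=C)c4O[C@@H](c4ccc(OCC=C)cc4)[C@@H]3ON=O)[C@H]2OCO[Si](C(C)C)(C(C)C)C(C)C)cc1
F5 | step 9 | (2R,3R)-3-[3,4-bis(allyloxy)-2-bromophenyl]-3-hydroxy-N-methoxy-N-methyl-2-[(triisopropylsilyloxy)methoxy]propanamide | CON(C)C(=O)[C@H](OCO[Si](C(C)C)(C(C)C)C(C)C)[C@H](O)c1ccc(OCC=C)c(OCC=C)c1Br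
A1 | alternative 1 | (2S,3R,4R)-7,8-bis(tert-butyldimethylsilyloxy)-2-[4-(tert-butyldimethylsilyloxy)phenyl]chroman-3,4-diol | O[C@@H]1c2ccc(O[Si](C)(C)C(C)(C)C)c(O[Si](C)(C)C(C)(C)C)c2O[C@@H](c2ccc(O[Si](C)(C)C(C)(C)C)cc2)[C@@H]1O
A2 | alternative 1 | (2R)-7,8-bis(tert-butyldimethylsilyloxy)-2-[4-(tert-butyldimethylsilyloxy)phenyl]-2H-chromene | [C@@H]1(c2ccc(O[Si](C)(C)C(C)(C)C)cc2)Oc2c(ccc(O[Si](C)(C)C(C)(C)C)c2O[Si](C)(C)C(C)(C)C)C=C1
A3 | alternative 2 | penta-O-allyl ether of the target with the 4'-phenol of half B free (half A 2R,3R,4R; half B 2S,3R,4R) | C=CCOc1ccc([C@H]2Oc3c(ccc(OCC=C)c3OCC=C)[C@@H](O[C@@H]3c4ccc(OCC=C)c(OCC=C)c4O[C@@H](c4ccc(O)cc4)[C@@H]3O)[C@H]2O)cc1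
A4 | alternative 2 | C-2 epimer of A3 in half B: bis-all-cis 4-O-4 ether (both halves 2R,3R,4R) with the 4'-phenol of half B free | C=CCOc1ccc([C@H]2Oc3c(ccc(OCC=C)c3OCC=C)[C@@H](O[C@@H]3c4ccc(OCC=C)c(OCC=C)c4O[C@H](c4ccc(O)cc4)[C@@H]3O)[C@H]2O)cc1
A5 | alternative 3 | hexa-O-allyl ether of the target skeleton with benzyldimethylsilyl in place of the 3-hydroxyl of half A and tert-butyldimethylsilyl on O-3 of half B | C=CCOc1ccc([C@H]2Oc3c(ccc(OCC=C)c3OCC=C)[C@@H](O[C@@H]3c4ccc(OCC=C)c(OCC=C)c4O[C@@H](c4ccc(OCC=C)cc4)[C@@H]3O[Si](C)(C)C(C)(C)C)[C@H]2[Si](C)(C)Cc5ccccc5)cc1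
A6 | alternative 3 | acetoxy[3,4-bis(allyloxy)-2-hydroxyphenyl]methyl ether on O-4 of the 3-O-tert-butyldimethylsilyl, tri-O-allyl half-B flavan-3,4-diol (mixture at the acetal carbon) | CC(=O)OC(c1ccc(OCC=C)c(OCC=C)c1O)O[C@@H]1c2ccc(OCC=C)c(OCC=C)c2O[C@@H](c2ccc(OCC=C)cc2)[C@@H]1O[Si](C)(C)C(C)(C)C
A7 | alternative 3 | (Z)-benzyl{2-[4-(allyloxy)phenyl]ethenyl}dimethylsilane | C=CCOc1ccc(cc1)/C=C\[Si](C)(C)Cc1ccccc1
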